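**Retrosynthetic overview**

1. Rings are lettered A (2,4,6-trihydroxyphenyl end) to F (3,4,5-trihydroxyphenyl end). The strategy rests on ring D, whose carbons D1 (O to ring C), D3, D4, D5 (three OH) and D6 (O to ring E) are five adjacent C–O carbons, with D2 the only C–H.
2. The target comes from a per-alkylated hexamer by global ether cleavage. Rings C, B and A are attached one at a time to the D1 oxygen by SNAr with 4-fluoro-3,5-dimethoxybenzaldehyde followed by Baeyer–Villiger (Dakin-type) oxidation.
3. Ring D is the only ring that is constructed. A 4-(1-ethoxyvinyl)cyclobutenone is opened thermally and closed again across D1–D2; D1, D6, D5 and D4 are the four squarate carbons, and D2 and D3 come from ethyl vinyl ether.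
4. The cyclobutenone comes from a mixed aryl methyl squarate, 1-ethoxyvinyllithium and methyl triflate. The squarate comes from squaric acid via its dichloride, methanol and the EF phenol, which is made from 3,4,5-trimethoxyphenol and the same fluoroaldehyde.
5. Order of rings: F and E are joined first (both bought as arenes), D is built on the E oxygen, then C, B and A are appended.

Key step: step 7

Remark on the chemistry: 4-fluoro-3,5-dimethoxybenzaldehyde is assumed to be purchasable. The cyclobutenone of step 6 is racemic at its one sp3 carbon; this centre becomes an aromatic carbon in step 7 and the target is achiral, so no stereocontrol is needed. The tertiary alkoxide of step 6 is capped as a methyl ether before the thermolysis, so that ring D is delivered as a single monophenol.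

**Route**

Step 1
Reactants: 1 3,4,5-trimethoxyphenol; 2 4-fluoro-3,5-dimethoxybenzaldehyde
Product: 3 3,5-dimethoxy-4-(3,4,5-trimethoxyphenoxy)benzaldehyde (EF aldehyde)
Conditions: Cs2CO3, DMSO, 100 °C
Reagents that add atoms: none
Why: Nucleophilic aromatic substitution (SNAr), in which the unhindered phenoxide of 1 adds at the fluorine-bearing carbon of 2, the para formyl group stabilises the Meisenheimer adduct and fluoride leaves.

Step 2
Reactants: 3 EF aldehyde
Product: 5 3,5-dimethoxy-4-(3,4,5-trimethoxyphenoxy)phenol (EF phenol), via EF aryl formate 4 (not isolated)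
Conditions: mCPBA, CH2Cl2, 0 °C to rt; then K2CO3, MeOH, rt
Reagents that add atoms: 3-chloroperoxybenzoic acid (mCPBA), OOC(=O)c1cccc(Cl)c1
Why: Baeyer–Villiger (Dakin-type) oxidation of an electron-rich benzaldehyde, in which the oxygenated aryl group migrates in preference to hydride to give the formate, which is cleaved by methanolysis, as in the known conversion of 3,4,5-trimethoxybenzaldehyde into 1.

Step 3
Reactants: 6 squaric acid
Product: 7 3,4-dichlorocyclobut-3-ene-1,2-dione (squaric acid dichloride)
Conditions: SOCl2, DMF (cat.), toluene, 80 °C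
Reagents that add atoms: thionyl chloride, ClS(Cl)=O
Why: Vilsmeier-catalysed conversion of the two vinylogous acid hydroxyls into vinylogous acid chlorides, the standard preparation of this dichloride.

Step 4
Reactants: 7 squaric acid dichloride
Product: 8 3-chloro-4-methoxycyclobut-3-ene-1,2-dione
Conditions: MeOH (1.0 equiv), Et2O, 0 °C to rt
Reagents that add atoms: methanol, CO
Why: Addition–elimination at one vinylogous acid chloride carbon; the methoxy group introduced first donates into the ring and deactivates the second chloride, so that one equivalent of methanol should stop at the monoester.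

Step 5
Reactants: 8 3-chloro-4-methoxycyclobut-3-ene-1,2-dione; 5 EF phenol
Product: 9 3-[3,5-dimethoxy-4-(3,4,5-trimethoxyphenoxy)phenoxy]-4-methoxycyclobut-3-ene-1,2-dione (mixed aryl methyl squarate)
Conditions: i-Pr2NEt, CH2Cl2, −40 to 0 °C
Reagents that add atoms: none
Why: Vinylogous esterification by addition–elimination, in which the amine-generated phenoxide attacks through oxygen at the chlorine-bearing sp2 carbon and chloride leaves in preference to methoxide, so the hindered D6–O–ring E ether is made at a squarate carbon and not by an aromatic coupling.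

Step 6
Reactants: 9 mixed aryl methyl squarate; 10 ethyl vinyl ether
Product: 13 4-(1-ethoxyvinyl)-3,4-dimethoxy-2-[3,5-dimethoxy-4-(3,4,5-trimethoxyphenoxy)phenoxy]cyclobut-2-en-1-one (racemic), via 1-ethoxyvinyllithium 11 (not isolated), via lithium alkoxide of the adduct 12 (not isolated)
Conditions: 10, t-BuLi, THF, −78 to 0 °C; then added to 9, THF, −78 °C; then MeOTf, −78 to −20 °C
Reagents that add atoms: methyl trifluoromethanesulfonate, COS(=O)(=O)C(F)(F)F
Why: 1,2-Addition of an α-alkoxyvinyllithium to a squarate ester carbonyl with O-methylation of the lithium alkoxide in the same flask; the carbonyl flanked by the methoxy-bearing carbon is conjugated only with the weakly donating and bulky aryloxy oxygen, so it is the more electrophilic and less shielded one and should take the nucleophile, which leaves the ketone next to the aryloxy carbon, and the new stereocentre is racemic and is erased in step 7.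

Step 7
Reactants: 13 4-(1-ethoxyvinyl)-3,4-dimethoxy-2-aryloxycyclobutenone
Product: 16 5-ethoxy-3,4-dimethoxy-2-[3,5-dimethoxy-4-(3,4,5-trimethoxyphenoxy)phenoxy]phenol (DEF phenol), via dienylketene 14 (not isolated), via cyclohexadienone 15 (not isolated)
Conditions: toluene (degassed), 110 °C
Reagents that add atoms: none
Why: Heating opens the cyclobutenone by a conrotatory 4π electrocyclic cleavage of the C1–C4 bond in which the C4 methoxy group, as the donor, rotates outward and the ethoxyvinyl group inward, so that dienylketene 14 forms with the enol ether cis to the ketene. Ring D then closes by a 6π electrocyclization that joins the ketene carbon (D1) to the terminal CH2 of the vinyl ether (D2), and the resulting cyclohexa-2,4-dienone 15 enolises to the phenol. The closest known reaction type is the Moore rearrangement of squarate-derived 4-alkenyl-4-hydroxy- or 4-alkoxycyclobutenones to hydroquinones and their monoethers. No stereocentre is created, and the single racemic centre of 13 is lost in the ring opening. The step needs outward rotation of the C4 oxygen, which the donor character of that methoxy group secures, and it needs ring closure to outrun capture of the ketene by the electron-rich ring E, which the intramolecular six-electron closure onto the nucleophilic enol ether terminus should secure. Because the C4 oxygen is already methylated, the only free hydroxyl of 16 is the ketene-derived one at D1, flanked by the ring C–H and by the carbon that carries ring E.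

Step 8
Reactants: 16 DEF phenol; 2 4-fluoro-3,5-dimethoxybenzaldehyde
Product: 17 4-{5-ethoxy-3,4-dimethoxy-2-[3,5-dimethoxy-4-(3,4,5-trimethoxyphenoxy)phenoxy]phenoxy}-3,5-dimethoxybenzaldehyde (CDEF aldehyde)
Conditions: Cs2CO3, DMSO (degassed), 110 °C
Reagents that add atoms: none
Why: SNAr of the D1 phenoxide, which has one free ortho position, at the para-formyl-activated C–F carbon; attack perpendicular to the ring plane limits the penalty from the two flanking methoxy groups.

Step 9
Reactants: 17 CDEF aldehyde
Product: 19 CDEF phenol (17 with the formyl group replaced by hydroxyl), via CDEF aryl formate 18 (not isolated)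
Conditions: mCPBA (1.2 equiv), CH2Cl2, 0 °C to rt; then K2CO3, MeOH, rt
Reagents that add atoms: 3-chloroperoxybenzoic acid (mCPBA), OOC(=O)c1cccc(Cl)c1
Why: Baeyer–Villiger (Dakin-type) oxidation as in step 2; the aldehyde reacts with the peracid much faster than the fully substituted alkoxyarene rings, so a small excess at low temperature should spare ring D.

Step 10
Reactants: 19 CDEF phenol; 2 4-fluoro-3,5-dimethoxybenzaldehyde
Product: 20 BCDEF aldehyde (19 carrying a 4-formyl-2,6-dimethoxyphenyl group on the ring C phenol oxygen)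
Conditions: Cs2CO3, DMSO, 100 °C
Reagents that add atoms: none
Why: SNAr as in step 1, with a phenoxide that again has two free ortho positions.

Step 11
Reactants: 20 BCDEF aldehyde
Product: 22 BCDEF phenol (20 with the formyl group replaced by hydroxyl), via BCDEF aryl formate 21 (not isolated)
Conditions: mCPBA (1.2 equiv), CH2Cl2, 0 °C to rt; then K2CO3, MeOH, rt
Reagents that add atoms: 3-chloroperoxybenzoic acid (mCPBA), OOC(=O)c1cccc(Cl)c1
Why: Baeyer–Villiger (Dakin-type) oxidation with aryl migration and formate methanolysis, as in steps 2 and 9.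

Step 12
Reactants: 22 BCDEF phenol; 2 4-fluoro-3,5-dimethoxybenzaldehyde
Product: 23 ABCDEF aldehyde (22 carrying a 4-formyl-2,6-dimethoxyphenyl group on the ring B phenol oxygen)
Conditions: Cs2CO3, DMSO, 100 °C
Reagents that add atoms: none
Why: SNAr as in steps 1 and 10; it installs ring A with its ether carbon between two methoxy groups and the formyl group para to it.

Step 13
Reactants: 23 ABCDEF aldehyde
Product: 25 ABCDEF phenol (tridecamethyl monoethyl ether of the target, free hydroxyl para to the ether oxygen on ring A), via ABCDEF aryl formate 24 (not isolated)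
Conditions: mCPBA (1.2 equiv), CH2Cl2, 0 °C to rt; then K2CO3, MeOH, rt
Reagents that add atoms: 3-chloroperoxybenzoic acid (mCPBA), OOC(=O)c1cccc(Cl)c1
Why: Baeyer–Villiger (Dakin-type) oxidation, which supplies the third oxygen of ring A at the carbon that carried the formyl group.

Step 14
Reactants: 25 ABCDEF phenol
Product: 26 CNP0175585.0 (target, pentadecaphenol)
Conditions: BBr3 (excess), CH2Cl2, −78 °C to rt; then H2O, 0 °C (argon)
Reagents that add atoms: none
Why: Lewis-acid-mediated cleavage of aryl alkyl ethers, in which bromide attacks the methyl or ethyl carbon of each boron-complexed ether, while the five diaryl ether bonds stay intact because neither of their carbons is open to SN2 attack.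

**Compound list**

1 | 3,4,5-trimethoxyphenol | COc1cc(O)cc(OC)c1OC | starting material
2 | 4-fluoro-3,5-dimethoxybenzaldehyde | COc1cc(C=O)cc(OC)c1F | starting material
3 | 3,5-dimethoxy-4-(3,4,5-trimethoxyphenoxy)benzaldehyde (EF aldehyde) | COc1cc(C=O)cc(OC)c1Oc1cc(OC)c(OC)c(OC)c1 | intermediate
4 | 3,5-dimethoxy-4-(3,4,5-trimethoxyphenoxy)phenyl formate (EF aryl formate) | COc1cc(OC=O)cc(OC)c1Oc1cc(OC)c(OC)c(OC)c1 | intermediate
5 | 3,5-dimethoxy-4-(3,4,5-trimethoxyphenoxy)phenol (EF phenol) | COc1cc(O)cc(OC)c1Oc1cc(OC)c(OC)c(OC)c1 | intermediate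
6 | squaric acid | OC1=C(O)C(=O)C1=O | starting material
7 | 3,4-dichlorocyclobut-3-ene-1,2-dione | ClC1=C(Cl)C(=O)C1=O | intermediate
8 | 3-chloro-4-methoxycyclobut-3-ene-1,2-dione | COC1=C(Cl)C(=O)C1=O | intermediate
9 | 3-[3,5-dimethoxy-4-(3,4,5-trimethoxyphenoxy)phenoxy]-4-methoxycyclobut-3-ene-1,2-dione | COC1=C(Oc2cc(OC)c(Oc3cc(OC)c(OC)c(OC)c3)c(OC)c2)C(=O)C1=O | intermediate
10 | ethyl vinyl ether | C=COCC | starting material
11 | 1-ethoxyvinyllithium | [Li]C(=C)OCC | intermediate
12 | lithium alkoxide of the adduct (lithium 1-(1-ethoxyvinyl)-2-methoxy-4-oxo-3-aryloxycyclobut-2-en-1-olate, racemic) | [Li+].CCOC(=C)C1([O-])C(OC)=C(Oc2cc(OC)c(Oc3cc(OC)c(OC)c(OC)c3)c(OC)c2)C1=O | intermediate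
13 | 4-(1-ethoxyvinyl)-3,4-dimethoxy-2-[3,5-dimethoxy-4-(3,4,5-trimethoxyphenoxy)phenoxy]cyclobut-2-en-1-one (racemic) | CCOC(=C)C1(OC)C(OC)=C(Oc2cc(OC)c(Oc3cc(OC)c(OC)c(OC)c3)c(OC)c2)C1=O | intermediate
14 | (3Z)-5-ethoxy-3,4-dimethoxy-2-[3,5-dimethoxy-4-(3,4,5-trimethoxyphenoxy)phenoxy]hexa-1,3,5-trien-1-one (dienylketene) | O=C=C(Oc1cc(OC)c(Oc2cc(OC)c(OC)c(OC)c2)c(OC)c1)/C(OC)=C(/OC)C(=C)OCC | intermediate
15 | 5-ethoxy-3,4-dimethoxy-2-[3,5-dimethoxy-4-(3,4,5-trimethoxyphenoxy)phenoxy]cyclohexa-2,4-dien-1-one | O=C1CC(OCC)=C(OC)C(OC)=C1Oc1cc(OC)c(Oc2cc(OC)c(OC)c(OC)c2)c(OC)c1 | intermediate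
16 | 5-ethoxy-3,4-dimethoxy-2-[3,5-dimethoxy-4-(3,4,5-trimethoxyphenoxy)phenoxy]phenol (DEF phenol) | CCOc1cc(O)c(Oc2cc(OC)c(Oc3cc(OC)c(OC)c(OC)c3)c(OC)c2)c(OC)c1OC | intermediate
17 | 4-{5-ethoxy-3,4-dimethoxy-2-[3,5-dimethoxy-4-(3,4,5-trimethoxyphenoxy)phenoxy]phenoxy}-3,5-dimethoxybenzaldehyde (CDEF aldehyde) | CCOc1cc(Oc2c(OC)cc(C=O)cc2OC)c(Oc2cc(OC)c(Oc3cc(OC)c(OC)c(OC)c3)c(OC)c2)c(OC)c1OC | intermediate
18 | CDEF aryl formate (formate ester of 19) | CCOc1cc(Oc2c(OC)cc(OC=O)cc2OC)c(Oc2cc(OC)c(Oc3cc(OC)c(OC)c(OC)c3)c(OC)c2)c(OC)c1OC | intermediate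
19 | 4-{5-ethoxy-3,4-dimethoxy-2-[3,5-dimethoxy-4-(3,4,5-trimethoxyphenoxy)phenoxy]phenoxy}-3,5-dimethoxyphenol (CDEF phenol) | CCOc1cc(Oc2c(OC)cc(O)cc2OC)c(Oc2cc(OC)c(Oc3cc(OC)c(OC)c(OC)c3)c(OC)c2)c(OC)c1OC | intermediate
20 | BCDEF aldehyde (4-formyl-2,6-dimethoxyphenyl ether of 19) | CCOc1cc(Oc2c(OC)cc(Oc3c(OC)cc(C=O)cc3OC)cc2OC)c(Oc2cc(OC)c(Oc3cc(OC)c(OC)c(OC)c3)c(OC)c2)c(OC)c1OC | intermediate
21 | BCDEF aryl formate (formate ester of 22) | CCOc1cc(Oc2c(OC)cc(Oc3c(OC)cc(OC=O)cc3OC)cc2OC)c(Oc2cc(OC)c(Oc3cc(OC)c(OC)c(OC)c3)c(OC)c2)c(OC)c1OC | intermediate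
22 | BCDEF phenol (4-hydroxy-2,6-dimethoxyphenyl ether of 19) | CCOc1cc(Oc2c(OC)cc(Oc3c(OC)cc(O)cc3OC)cc2OC)c(Oc2cc(OC)c(Oc3cc(OC)c(OC)c(OC)c3)c(OC)c2)c(OC)c1OC | intermediate
23 | ABCDEF aldehyde (4-formyl-2,6-dimethoxyphenyl ether of 22) | CCOc1cc(Oc2c(OC)cc(Oc3c(OC)cc(Oc4c(OC)cc(C=O)cc4OC)cc3OC)cc2OC)c(Oc2cc(OC)c(Oc3cc(OC)c(OC)c(OC)c3)c(OC)c2)c(OC)c1OC | intermediate
24 | ABCDEF aryl formate (formate ester of 25) | CCOc1cc(Oc2c(OC)cc(Oc3c(OC)cc(Oc4c(OC)cc(OC=O)cc4OC)cc3OC)cc2OC)c(Oc2cc(OC)c(Oc3cc(OC)c(OC)c(OC)c3)c(OC)c2)c(OC)c1OC | intermediate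
25 | ABCDEF phenol (4-hydroxy-2,6-dimethoxyphenyl ether of 22; tridecamethyl monoethyl ether of the target) | CCOc1cc(Oc2c(OC)cc(Oc3c(OC)cc(Oc4c(OC)cc(O)cc4OC)cc3OC)cc2OC)c(Oc2cc(OC)c(Oc3cc(OC)c(OC)c(OC)c3)c(OC)c2)c(OC)c1OC | intermediate
26 | CNP0175585.0 | Oc1cc(O)c(Oc2cc(O)c(Oc3cc(O)c(Oc4cc(O)c(O)c(O)c4Oc4cc(O)c(Oc5cc(O)c(O)c(O)c5)c(O)c4)c(O)c3)c(O)c2)c(O)c1 | target

**Step count and risks**

Total step count: 14. Longest linear sequence: 12 steps (steps 1, 2, 5 to 14 from 3,4,5-trimethoxyphenol; equally steps 3 to 14 from squaric acid).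

Steps most likely to fail:

Step 6. The vinyllithium may not discriminate well enough between the two ring carbonyls of 9, it may add to the aryloxy-bearing carbon and expel aryloxide, and the hindered tertiary lithium alkoxide may be methylated slowly and fragment on warming. The fallback sets out from 9 and 11 and separates the three events. Reagent 11 is transmetalated with anhydrous CeCl3 to lower its basicity, added to 9 at −78 °C and quenched with aqueous NH4Cl, and the free tertiary alcohol 4-(1-ethoxyvinyl)-4-hydroxy-3-methoxy-2-[3,5-dimethoxy-4-(3,4,5-trimethoxyphenoxy)phenoxy]cyclobut-2-en-1-one F1 is isolated, which allows any regioisomeric adduct to be removed by chromatography. Thermolysis of the alcohol in degassed toluene at 110 °C should then give the hydroquinone 5-ethoxy-3-methoxy-2-[3,5-dimethoxy-4-(3,4,5-trimethoxyphenoxy)phenoxy]benzene-1,4-diol F2. Its two hydroxyls are told apart after ring formation by their surroundings: the one next to the ring C–H is arylated with 2 (one equivalent of Cs2CO3, degassed DMSO) to give the hydroxy aldehyde 4-{5-ethoxy-4-hydroxy-3-methoxy-2-[3,5-dimethoxy-4-(3,4,5-trimethoxyphenoxy)phenoxy]phenoxy}-3,5-dimethoxybenzaldehyde F3. The remaining phenol, flanked by two alkoxy groups, is methylated with MeI and K2CO3 in acetone, and the route is rejoined at 17.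

Step 8. Addition of the ortho-substituted, oxidation-prone D1 phenoxide to a C–F carbon that lies between two methoxy groups and is activated only by a para formyl group may be too slow, so that the phenoxide degrades at the temperature needed. The fallback sets out from 16 and replaces the uncatalysed substitution by a copper-catalysed Ullmann-type C–O coupling with purchasable 4-bromo-3,5-dimethoxybenzaldehyde (CuI, picolinic acid, K3PO4, DMSO, 90 °C). It delivers the same aldehyde and comes back to the route at 17 without a new intermediate.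

Step 14. Cleavage of fourteen alkyl ethers in one operation may stall at partially alkylated stages (the ethyl ether and the ethers wedged between aryloxy groups last), and the pyrogallol-type rings D and F may oxidise in air during isolation of the free polyphenol. The fallback sets out from 25 and changes the way the product is secured. After the BBr3 treatment and quench the crude material is not purified but acetylated (Ac2O, pyridine, DMAP) to the pentadecaacetate of the target F4, which is stable to air and can be chromatographed on silica; fractions that still carry alkyl groups are returned to the cleavage. Acid-catalysed methanolysis of the pure acetate (AcCl in degassed MeOH, rt) then releases 26 under non-oxidising, non-basic conditions.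

**Further compounds**

F1 | step 6 | 4-(1-ethoxyvinyl)-4-hydroxy-3-methoxy-2-[3,5-dimethoxy-4-(3,4,5-trimethoxyphenoxy)phenoxy]cyclobut-2-en-1-one (racemic) | CCOC(=C)C1(O)C(OC)=C(Oc2cc(OC)c(Oc3cc(OC)c(OC)c(OC)c3)c(OC)c2)C1=O
F2 | step 6 | 5-ethoxy-3-methoxy-2-[3,5-dimethoxy-4-(3,4,5-trimethoxyphenoxy)phenoxy]benzene-1,4-diol | CCOc1cc(O)c(Oc2cc(OC)c(Oc3cc(OC)c(OC)c(OC)c3)c(OC)c2)c(OC)c1O
F3 | step 6 | 4-{5-ethoxy-4-hydroxy-3-methoxy-2-[3,5-dimethoxy-4-(3,4,5-trimethoxyphenoxy)phenoxy]phenoxy}-3,5-dimethoxybenzaldehyde | CCOc1cc(Oc2c(OC)cc(C=O)cc2OC)c(Oc2cc(OC)c(Oc3cc(OC)c(OC)c(OC)c3)c(OC)c2)c(OC)c1O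
F0 | step 8 | none | none
F4 | step 14 | pentadecaacetate of CNP0175585.0 | CC(=O)Oc1cc(OC(C)=O)c(Oc2cc(OC(C)=O)c(Oc3cc(OC(C)=O)c(Oc4cc(OC(C)=O)c(OC(C)=O)c(OC(C)=O)c4Oc4cc(OC(C)=O)c(Oc5cc(OC(C)=O)c(OC(C)=O)c(OC(C)=O)c5)c(OC(C)=O)c4)c(OC(C)=O)c3)c(OC(C)=O)c2)c(OC(C)=O)c1
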